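# Synthesis proposal for CNP0214453.1, (2S)-7,3',4'-trihydroxy-6-methoxy-8,2'-diprenylflavan (18)

Abbreviations: prenyl = 3-methylbut-2-en-1-yl; TBS = tert-butyldimethylsilyl; MOM = methoxymethyl. Flavan numbering is used: O1, C2, C3, C4, C4a, C5–C8, C8a for the chroman; C1'–C6' for ring B.

## The problem

Target 18 is a flavan. Ring A carries OMe at C6, OH at C7 and a prenyl group at C8, ring C is O1–C2–C3–C4, and C2 bears a 3',4'-dihydroxy-2'-prenylphenyl ring B. The descriptor at C2 works out as S (O1 > C1' > C3 > H).

- **Stereocentre.** C2 is the only stereocentre and has no neighbour to relay from, so its configuration must come from a reagent or catalyst.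
- **Lability of C2.** O4'–H is para to C1', so C2–O1 is a para-hydroxybenzyl aryl ether. It can ionise to a para-quinone methide of ring B under acid, base or heat, so any deprotection after ring closure puts the stereocentre at risk.
- **Prenyl groups.** Both sit in crowded slots next to phenolic oxygens (C8 between O1 and O7; C2' between C1' and O3'). They do not survive hydrogenation, strong acid (chroman formation with the neighbouring OH) or electrophilic halogen.
- **Regiochemistry and oxidation.** Ring A is pentasubstituted and ring B is 1,2,3,4-tetrasubstituted, so substituent positions must be fixed by construction. The catechol and ring A oxidise easily.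
- **Feature that enables the key step.** Because O4'–H is para to C1', C2 is the exocyclic carbon of a latent para-quinone methide of ring B. O1 is a phenolic oxygen of ring A held four atoms away (C8a, C4a, C4, C3) and can add to C2 to close the six-membered ring C.
- **Second feature.** Ring A together with O1, C2, C3 and C4 is, atom for atom, the skeleton of the coumarin scopoletin 1.

## Retrosynthesis

**O1–C2 (18 ⇒ 17 ⇒ 16).** The first cut is the aryl ether bond O1–C2. In the forward sense O1–H adds to C2 of para-quinone methide 17, which forms by loss of water from the racemic para-hydroxybenzylic alcohol 16. This cut is preferred over C2–C1' or an SN2 closure at C2 because it turns the lability of C2 into an advantage. Both enantiomers of 16, and the styrene that 17 can tautomerise to, pass through one planar intermediate. The precursor therefore needs no stereocentre and no protecting group, and the step can be the last one. The precursor is acyclic and racemic. The forward reaction must select one face of C2 under a chiral Brønsted acid and must close through O1 faster than the 2'-prenyl alkene can capture C2.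

**Phenol protection (16 ⇒ 15).** 16 is too sensitive to carry, so it is unveiled just before use from tris-silyl ether 15. Silyl ethers are chosen because buffered fluoride removes them without acid. An acid-labile group would turn the para-oxygenated benzylic alcohol into racemic flavan before the catalyst is present.

**C2–C1' (15 ⇒ 13 + 14, from 12 and 6).** Since the key step accepts a racemic carbinol, C2 can be created in the fragment coupling itself. Aryllithium 13 (from bromide 12) adds to aldehyde 14, the open form of lactol 6, which holds C2, C3, C4 and ring A. An aldol union at C2–C3 would give a ketone that needs an asymmetric reduction. Here no redox adjustment follows the coupling. The cut gives two halves of equal size, each with one prenyl group. The forward step needs clean bromine–lithium exchange next to a prenyl group and addition to an enolisable aldehyde at low temperature.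

**Ring A half (6 ⇒ 5 ⇒ 4 ⇒ 3 ⇒ 2 ⇒ 1).** Lactol 6 is the half-reduced form of dihydrocoumarin 5. Its O1, C2–C4 and 6-methoxy-7-oxy ring are those of scopoletin 1; only the five carbons at C8 are missing. They enter by aromatic Claisen rearrangement of the 7-O-(1,1-dimethylallyl) ether 3. O7 has one free ortho position (C6 bears OMe), so the prenyl group can only arrive at C8, giving 4, which is silylated in the same flask to 5. Hydrogenation of C3=C4 (1 → 2) comes first, before any prenyl group exists. Four operations on a natural coumarin replace the de novo assembly of a pentasubstituted benzene.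

**Ring B half (12 ⇒ 11 ⇒ 10 ⇒ 9 ⇒ 8 ⇒ 7).** In 12 the prenyl group lies between the bromine (future C1') and O3'. That carbon is the only C–H of bis-MOM ether 8 flanked by both a bromine and an acetal oxygen. An amide base should remove it selectively (aryllithium 9), and a prenyl electrophile then gives 10. A Claisen route was set aside because the two oxygens of 4-bromocatechol 7 cannot be told apart. The acetal groups that direct the metalation are exchanged for silyl groups (10 → 11 → 12) so that the end game is free of acid.

## Roads not taken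

**Alternative 1:** the most obvious plan. Cut O1–C2 as an SN2 displacement and C2–C3 by aldol chemistry.
- Forward: Claisen–Schmidt condensation to retro-chalcone A1, 1,4-reduction, enantioselective ketone reduction to (1R)-carbinol A2, Mitsunobu closure with inversion, then removal of the MOM groups.
- Why the chosen plan is better: the stereocentre would be bought one step before a closure that must displace a para-oxygenated benzylic alcohol flanked by an ortho-prenyl group, where ionisation competes with SN2. Every phenol except O1–H must stay protected through the closure, so the last step is a deprotection of the finished para-oxygenated flavan, the very operation that endangers C2. The enone reduction must also spare two prenyl groups, and ring A must be built as a salicylaldehyde instead of being taken from 1.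

**Alternative 2:** cut O1–C2 and C3–C4 together.
- Forward: hetero-Diels–Alder reaction of the ortho-quinone methide released from salicyl alcohol A3 with styrene A4.
- Why the chosen plan is better: this is the most convergent plan on paper, but enantiocontrol for a CH2-terminated ortho-quinone methide and a styrene with no binding group near the alkene has no close analogy. Two prenyl alkenes would compete as 2π partners. A3 is a self-condensing benzylic alcohol. If the cycloaddition is stepwise it passes through the same ring B benzylic cation as the chosen step, but intermolecularly and without a catalyst-bound nucleophile.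

**Alternative 3:** cut C2–C1' at the acetal oxidation level.
- Forward: catalytic enantioselective addition of boronic acid A6 to the benzopyrylium ion from chromene acetal A5, giving flavene A7, then reduction of C3=C4.
- Why the chosen plan is better: A6 attacks through an ipso carbon with an ortho-prenyl group, the weak point of that reaction class. A7 would then require reduction of one cis-disubstituted alkene beside two trisubstituted ones and an allylic, benzylic C2–O bond. A7 can also racemise by reversible electrocyclic opening of its 2H-pyran ring. The chosen plan sets C2 in the last step and has no alkene to differentiate.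

Key step: step 11

Remark on the chemistry: tert-butyl 2-methylbut-3-en-2-yl carbonate is taken as a catalogue reagent; it is otherwise made in one operation from 2-methylbut-3-en-2-ol and di-tert-butyl dicarbonate.

## Route

Step 1
Reactants: 1 scopoletin (7-hydroxy-6-methoxy-2H-chromen-2-one)
Product: 2 7-hydroxy-6-methoxychroman-2-one
Conditions: H2 (4 bar), 10% Pd/C, AcOH–EtOAc, 50 °C
Reagents that add atoms: none
Why: Catalytic hydrogenation of the conjugated lactone alkene C3=C4, done first because no later intermediate tolerates hydrogenation; a non-nucleophilic solvent keeps the aryl lactone closed.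

Step 2
Reactants: 2 7-hydroxy-6-methoxychroman-2-one
Product: 3 6-methoxy-7-[(2-methylbut-3-en-2-yl)oxy]chroman-2-one
Conditions: Pd(PPh3)4 (5 mol %), tert-butyl 2-methylbut-3-en-2-yl carbonate (1.5 equiv), THF, 0 °C
Reagents that add atoms: tert-butyl 2-methylbut-3-en-2-yl carbonate, CC(C)(C)OC(=O)OC(C)(C)C=C
Why: Decarboxylative Tsuji–Trost O-allylation: zerovalent palladium ionises the tertiary carbonate and the phenoxide attacks the more substituted allyl terminus under kinetic control. No external base is added, so the lactone should survive.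

Step 3
Reactants: 3 6-methoxy-7-[(2-methylbut-3-en-2-yl)oxy]chroman-2-one
Product: 5 7-[(tert-butyldimethylsilyl)oxy]-6-methoxy-8-(3-methylbut-2-en-1-yl)chroman-2-one, via 8-prenyl phenol 4 (not isolated)
Conditions: o-xylene, 140 °C, sealed tube; then 0 °C, 2,6-lutidine, TBSOTf
Reagents that add atoms: tert-butyldimethylsilyl trifluoromethanesulfonate, CC(C)(C)[Si](C)(C)OS(=O)(=O)C(F)(F)F
Why: Aromatic Claisen rearrangement ([3,3]) places the inverted allyl unit, i.e. a prenyl group, on C8, the only free ortho position of O7 (C6 bears OMe and cannot rearomatise). The hindered phenol 4 is then silylated in the same flask before it can attack the lactone or its own prenyl group.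

Step 4
Reactants: 5 7-[(tert-butyldimethylsilyl)oxy]-6-methoxy-8-(3-methylbut-2-en-1-yl)chroman-2-one
Product: 6 rac-7-[(tert-butyldimethylsilyl)oxy]-6-methoxy-8-(3-methylbut-2-en-1-yl)chroman-2-ol
Conditions: i-Bu2AlH (1.1 equiv), CH2Cl2, −78 °C; aq. potassium sodium tartrate
Reagents that add atoms: none
Why: Half-reduction of a six-membered aryl lactone to the lactol; the tetrahedral aluminium alkoxide persists at −78 °C. The lactol carbon is racemic, which is of no consequence.

Step 5
Reactants: 7 4-bromobenzene-1,2-diol
Product: 8 4-bromo-1,2-bis(methoxymethoxy)benzene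
Conditions: MOMCl, i-Pr2NEt, CH2Cl2, 0 °C to rt
Reagents that add atoms: chloromethyl methyl ether, COCCl
Why: Standard acetal protection of both phenols; the MOM oxygen is needed as the directing group in step 6.

Step 6
Reactants: 8 4-bromo-1,2-bis(methoxymethoxy)benzene
Product: 10 1-bromo-3,4-bis(methoxymethoxy)-2-(3-methylbut-2-en-1-yl)benzene, via aryllithium 9 (not isolated)
Conditions: LiN(i-Pr)2, THF, −78 °C; then CuBr·SMe2 (10 mol %), prenyl bromide, −78 to −40 °C
Reagents that add atoms: 1-bromo-3-methylbut-2-ene, CC(C)=CCBr
Why: Directed ortho-metalation at the only C–H flanked by bromine and a chelating MOM oxygen; an amide base deprotonates without bromine–lithium exchange. Copper-mediated allylic substitution at the primary carbon of the prenyl electrophile then forms the C2'–prenyl bond.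

Step 7
Reactants: 10 1-bromo-3,4-bis(methoxymethoxy)-2-(3-methylbut-2-en-1-yl)benzene
Product: 11 4-bromo-3-(3-methylbut-2-en-1-yl)benzene-1,2-diol
Conditions: HCl (2 M in MeOH), 0 °C to rt
Reagents that add atoms: none
Why: Acid-catalysed acetal exchange to methanol releases the catechol. Brief exposure to dilute acid should leave the prenyl group intact, since closure to a dimethylchroman needs stronger acid or heat.

Step 8
Reactants: 11 4-bromo-3-(3-methylbut-2-en-1-yl)benzene-1,2-diol
Product: 12 1-bromo-3,4-bis[(tert-butyldimethylsilyl)oxy]-2-(3-methylbut-2-en-1-yl)benzene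
Conditions: TBSCl, imidazole, DMF, rt
Reagents that add atoms: tert-butyldimethylsilyl chloride, CC(C)(C)[Si](C)(C)Cl
Why: Routine silylation of a catechol; it gives ring B the fluoride-labile protection that the acid-free end game requires.

Step 9
Reactants: 12 1-bromo-3,4-bis[(tert-butyldimethylsilyl)oxy]-2-(3-methylbut-2-en-1-yl)benzene; 6 rac-7-[(tert-butyldimethylsilyl)oxy]-6-methoxy-8-(3-methylbut-2-en-1-yl)chroman-2-ol
Product: 15 rac-1-{3,4-bis[(tert-butyldimethylsilyl)oxy]-2-(3-methylbut-2-en-1-yl)phenyl}-3-{4-[(tert-butyldimethylsilyl)oxy]-2-hydroxy-5-methoxy-3-(3-methylbut-2-en-1-yl)phenyl}propan-1-ol, via aryllithium 13 (not isolated), via sodium phenoxide aldehyde 14 (not isolated)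
Conditions: 12, t-BuLi (2.0 equiv), THF, −78 °C; 6, NaH (1.0 equiv), THF, 0 °C; combine at −78 °C, then −40 °C; aq. NH4Cl
Reagents that add atoms: none
Why: Bromine–lithium exchange gives 13, whose silyloxy groups are not ortho to lithium, so no silyl migration is expected. Deprotonated 6 opens to phenoxide aldehyde 14, and 1,2-addition of 13 forms C2–C1' and the carbinol in one operation. The carbinol is racemic by design because step 11 is stereoconvergent.

Step 10
Reactants: 15 rac-1-{3,4-bis[(tert-butyldimethylsilyl)oxy]-2-(3-methylbut-2-en-1-yl)phenyl}-3-{4-[(tert-butyldimethylsilyl)oxy]-2-hydroxy-5-methoxy-3-(3-methylbut-2-en-1-yl)phenyl}propan-1-ol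
Product: 16 rac-1-[3,4-dihydroxy-2-(3-methylbut-2-en-1-yl)phenyl]-3-[2,4-dihydroxy-5-methoxy-3-(3-methylbut-2-en-1-yl)phenyl]propan-1-ol
Conditions: Bu4NF (3.3 equiv), AcOH (3.3 equiv), THF, 0 °C, argon; pH 7 phosphate buffer work-up
Reagents that add atoms: none
Why: Fluoride cleavage of three aryl silyl ethers under buffered conditions; hydroxide is too poor a leaving group for the benzylic alcohol to ionise here. The oxygen-sensitive pentaol is used at once without chromatography.

Step 11
Reactants: 16 rac-1-[3,4-dihydroxy-2-(3-methylbut-2-en-1-yl)phenyl]-3-[2,4-dihydroxy-5-methoxy-3-(3-methylbut-2-en-1-yl)phenyl]propan-1-ol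
Product: 18 (2S)-2-[3,4-dihydroxy-2-(3-methylbut-2-en-1-yl)phenyl]-6-methoxy-8-(3-methylbut-2-en-1-yl)chroman-7-ol, via para-quinone methide 17 (not isolated)
Conditions: (R)-3,3'-bis(2,4,6-triisopropylphenyl)-1,1'-binaphthalene-2,2'-diyl hydrogen phosphate (10 mol %), 5 Å molecular sieves, CH2Cl2–toluene (0.01 M), −20 °C, argon
Reagents that add atoms: none
Why: Proposed new method: the phosphoric acid should ionise the para-hydroxybenzylic C2–OH of either enantiomer of 16 (or reprotonate the styrene tautomer that forms reversibly by loss of H3) to the same planar para-quinone methide 17, so the configuration of 16 is erased and C2 is set only in the C–O bond formation; the closest known reaction type is the chiral-phosphoric-acid-catalysed enantioselective 1,6-addition of nucleophiles to para-quinone methides generated in situ from racemic para-hydroxybenzylic alcohols. Ring C closes by a 6-exo-trig oxa-1,6-addition of O1 to C2, the exocyclic carbon of 17. C2 is under catalyst control: the phosphate can be held by the O3'–H/O4' edge of 17 and by O1–H, and its 2,4,6-triisopropylphenyl walls are expected to leave the Si face of C2 open, which gives (2S); if the (R)-acid favours the Re face, its commercially available antipode is used. Regioselectivity is secured by the substrate, since O1–H is the only hydroxyl that can reach C2 in a ring smaller than eight (O7–H is para to the tether). Chemoselectivity over a 5-exo attack of the 2'-prenyl alkene on C2 rests on the weak acid and non-polar medium, in which 17 should react as a neutral hydrogen-bonded acceptor with the phenol by proton relay, not as a free benzylic cation. An acid of this strength at −20 °C should not touch the prenyl groups, and the sieves remove water so that closure is not reversed through 16. The product is itself a para-hydroxybenzyl aryl ether, so the reaction is stopped at full conversion and worked up cold and neutral.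

## Compound list

1 | scopoletin (7-hydroxy-6-methoxy-2H-chromen-2-one) | COc1cc2ccc(=O)oc2cc1O | starting material
2 | 7-hydroxy-6-methoxychroman-2-one | COc1cc2CCC(=O)Oc2cc1O | intermediate
3 | 6-methoxy-7-[(2-methylbut-3-en-2-yl)oxy]chroman-2-one | COc1cc2CCC(=O)Oc2cc1OC(C)(C)C=C | intermediate
4 | 7-hydroxy-6-methoxy-8-(3-methylbut-2-en-1-yl)chroman-2-one (not isolated) | COc1cc2CCC(=O)Oc2c(CC=C(C)C)c1O | intermediate
5 | 7-[(tert-butyldimethylsilyl)oxy]-6-methoxy-8-(3-methylbut-2-en-1-yl)chroman-2-one | COc1cc2CCC(=O)Oc2c(CC=C(C)C)c1O[Si](C)(C)C(C)(C)C | intermediate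
6 | rac-7-[(tert-butyldimethylsilyl)oxy]-6-methoxy-8-(3-methylbut-2-en-1-yl)chroman-2-ol | COc1cc2CCC(O)Oc2c(CC=C(C)C)c1O[Si](C)(C)C(C)(C)C | intermediate
7 | 4-bromobenzene-1,2-diol | Oc1ccc(Br)cc1O | starting material
8 | 4-bromo-1,2-bis(methoxymethoxy)benzene | COCOc1ccc(Br)cc1OCOC | intermediate
9 | [6-bromo-2,3-bis(methoxymethoxy)phenyl]lithium (not isolated) | COCOc1ccc(Br)c([Li])c1OCOC | intermediate
10 | 1-bromo-3,4-bis(methoxymethoxy)-2-(3-methylbut-2-en-1-yl)benzene | COCOc1ccc(Br)c(CC=C(C)C)c1OCOC | intermediate
11 | 4-bromo-3-(3-methylbut-2-en-1-yl)benzene-1,2-diol | Oc1ccc(Br)c(CC=C(C)C)c1O | intermediate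
12 | 1-bromo-3,4-bis[(tert-butyldimethylsilyl)oxy]-2-(3-methylbut-2-en-1-yl)benzene | CC(C)=CCc1c(Br)ccc(O[Si](C)(C)C(C)(C)C)c1O[Si](C)(C)C(C)(C)C | intermediate
13 | {3,4-bis[(tert-butyldimethylsilyl)oxy]-2-(3-methylbut-2-en-1-yl)phenyl}lithium (not isolated) | CC(C)=CCc1c([Li])ccc(O[Si](C)(C)C(C)(C)C)c1O[Si](C)(C)C(C)(C)C | intermediate
14 | sodium 3-[(tert-butyldimethylsilyl)oxy]-4-methoxy-2-(3-methylbut-2-en-1-yl)-6-(3-oxopropyl)phenolate (not isolated) | COc1cc(CCC=O)c([O-])c(CC=C(C)C)c1O[Si](C)(C)C(C)(C)C.[Na+] | intermediate
15 | rac-1-{3,4-bis[(tert-butyldimethylsilyl)oxy]-2-(3-methylbut-2-en-1-yl)phenyl}-3-{4-[(tert-butyldimethylsilyl)oxy]-2-hydroxy-5-methoxy-3-(3-methylbut-2-en-1-yl)phenyl}propan-1-ol | COc1cc(CCC(O)c2ccc(O[Si](C)(C)C(C)(C)C)c(O[Si](C)(C)C(C)(C)C)c2CC=C(C)C)c(O)c(CC=C(C)C)c1O[Si](C)(C)C(C)(C)C | intermediate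
16 | rac-1-[3,4-dihydroxy-2-(3-methylbut-2-en-1-yl)phenyl]-3-[2,4-dihydroxy-5-methoxy-3-(3-methylbut-2-en-1-yl)phenyl]propan-1-ol | COc1cc(CCC(O)c2ccc(O)c(O)c2CC=C(C)C)c(O)c(CC=C(C)C)c1O | intermediate
17 | 4-{3-[2,4-dihydroxy-5-methoxy-3-(3-methylbut-2-en-1-yl)phenyl]propylidene}-2-hydroxy-3-(3-methylbut-2-en-1-yl)cyclohexa-2,5-dien-1-one (alkene geometry not defined; not isolated) | COc1cc(CCC=C2C=CC(=O)C(O)=C2CC=C(C)C)c(O)c(CC=C(C)C)c1O | intermediate
18 | (2S)-2-[3,4-dihydroxy-2-(3-methylbut-2-en-1-yl)phenyl]-6-methoxy-8-(3-methylbut-2-en-1-yl)chroman-7-ol | COc1cc2c(c(CC=C(C)C)c1O)O[C@H](c1ccc(O)c(O)c1CC=C(C)C)CC2 | target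

## Step count and risk

Total: 11 steps. Longest linear sequence: 7 steps (steps 1–4, 9, 10, 11; the ring B branch, steps 5–8, 9, 10, 11, is equally long).

**Step 11 (key step).**
- What may go wrong: weak face discrimination, because five hydroxyl groups offer the phosphate several binding modes and an uncatalysed closure can run alongside. Capture of C2 by the 2'-prenyl alkene (5-exo carbocyclisation) if the intermediate gains free-cation character. Erosion of configuration by re-ionisation of the product on long exposure to the acid.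
- Fallback (known chemistry; sets out from 5 and 12, returns at 18): aryllithium 13, made from 12 as in step 9, is added to lactone 5 (THF, −78 °C) and opens it to 1-{3,4-bis[(tert-butyldimethylsilyl)oxy]-2-prenylphenyl}-3-{4-[(tert-butyldimethylsilyl)oxy]-2-hydroxy-5-methoxy-3-prenylphenyl}propan-1-one F1. Corey–Bakshi–Shibata reduction, using (S)-1-methyl-3,3-diphenyltetrahydro-1H,3H-pyrrolo[1,2-c][1,3,2]oxazaborole and catecholborane in toluene at −78 °C, should give the (1R)-carbinol F2. Mitsunobu closure (PPh3, diisopropyl azodicarboxylate, THF, 0 °C) through the free ring A phenol, with inversion, gives the tris-silyl (2S)-flavan F3. Bu4NF/AcOH in THF at 0 °C then gives 18.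

**Step 9.**
- What may go wrong: proton transfer from the enolisable aldehyde to the hindered, ortho-substituted aryllithium instead of addition, made worse by aggregation of the phenoxide and by incomplete opening of the lactolate.
- Fallback (sets out from 5, returns at 16): the electrophile is changed to an acyclic, fully protected aldehyde. Methanolysis of 5 (NaOMe cat., MeOH, 0 °C) gives methyl 3-{4-[(tert-butyldimethylsilyl)oxy]-2-hydroxy-5-methoxy-3-prenylphenyl}propanoate F4. Silylation (TBSCl, imidazole, DMF) gives the bis-silyl ester F5. i-Bu2AlH (CH2Cl2, −78 °C) gives 3-{2,4-bis[(tert-butyldimethylsilyl)oxy]-5-methoxy-3-prenylphenyl}propanal F6. Addition of 13 gives the tetrakis-silyl carbinol F7, and Bu4NF/AcOH gives 16.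

**Step 6.**
- What may go wrong: attack of the aryl nucleophile at the tertiary end of the prenyl electrophile, and loss of lithium bromide from the ortho-bromoaryllithium if the coupling needs warming.
- Fallback (sets out from 8, returns at 10): the same metalation is quenched at −78 °C with allyl bromide, which reacts fast and has no regiochemical ambiguity, to give 2-allyl-1-bromo-3,4-bis(methoxymethoxy)benzene F8. Olefin cross-metathesis with 2-methylbut-2-ene (second-generation Grubbs catalyst RuCl2(=CHPh)(PCy3)(H2IMes), 40 °C) then builds the prenyl terminus and gives 10.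

**Step 3.**
- What may go wrong: fragmentation of the tertiary allyl ether (loss of isoprene) in competition with the sigmatropic shift, and acyl transfer from the aryl lactone to the liberated phenol at 140 °C.
- Fallback (sets out from 1, returns at 5): the rearrangement is run on the robust aromatic coumarin and C3=C4 is reduced afterwards by hydride. O-Allylation of 1 as in step 2 gives 6-methoxy-7-[(2-methylbut-3-en-2-yl)oxy]-2H-chromen-2-one F9. Claisen rearrangement gives 7-hydroxy-6-methoxy-8-prenyl-2H-chromen-2-one F10. Silylation gives its TBS ether F11. Copper hydride conjugate reduction (Cu(OAc)2·H2O cat., 1,2-bis(diphenylphosphino)benzene, polymethylhydrosiloxane, t-BuOH, toluene), which leaves isolated trisubstituted alkenes alone, gives 5.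

## Further compounds

F1 | step 11 | 1-{3,4-bis[(tert-butyldimethylsilyl)oxy]-2-(3-methylbut-2-en-1-yl)phenyl}-3-{4-[(tert-butyldimethylsilyl)oxy]-2-hydroxy-5-methoxy-3-(3-methylbut-2-en-1-yl)phenyl}propan-1-one | COc1cc(CCC(=O)c2ccc(O[Si](C)(C)C(C)(C)C)c(O[Si](C)(C)C(C)(C)C)c2CC=C(C)C)c(O)c(CC=C(C)C)c1O[Si](C)(C)C(C)(C)C
F2 | step 11 | (1R)-1-{3,4-bis[(tert-butyldimethylsilyl)oxy]-2-(3-methylbut-2-en-1-yl)phenyl}-3-{4-[(tert-butyldimethylsilyl)oxy]-2-hydroxy-5-methoxy-3-(3-methylbut-2-en-1-yl)phenyl}propan-1-ol | COc1cc(CC[C@@H](O)c2ccc(O[Si](C)(C)C(C)(C)C)c(O[Si](C)(C)C(C)(C)C)c2CC=C(C)C)c(O)c(CC=C(C)C)c1O[Si](C)(C)C(C)(C)C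
F3 | step 11 | (2S)-2-{3,4-bis[(tert-butyldimethylsilyl)oxy]-2-(3-methylbut-2-en-1-yl)phenyl}-7-[(tert-butyldimethylsilyl)oxy]-6-methoxy-8-(3-methylbut-2-en-1-yl)chromane | COc1cc2c(c(CC=C(C)C)c1O[Si](C)(C)C(C)(C)C)O[C@H](c1ccc(O[Si](C)(C)C(C)(C)C)c(O[Si](C)(C)C(C)(C)C)c1CC=C(C)C)CC2
F4 | step 9 | methyl 3-{4-[(tert-butyldimethylsilyl)oxy]-2-hydroxy-5-methoxy-3-(3-methylbut-2-en-1-yl)phenyl}propanoate | COC(=O)CCc1cc(OC)c(O[Si](C)(C)C(C)(C)C)c(CC=C(C)C)c1O
F5 | step 9 | methyl 3-{2,4-bis[(tert-butyldimethylsilyl)oxy]-5-methoxy-3-(3-methylbut-2-en-1-yl)phenyl}propanoate | COC(=O)CCc1cc(OC)c(O[Si](C)(C)C(C)(C)C)c(CC=C(C)C)c1O[Si](C)(C)C(C)(C)C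
F6 | step 9 | 3-{2,4-bis[(tert-butyldimethylsilyl)oxy]-5-methoxy-3-(3-methylbut-2-en-1-yl)phenyl}propanal | O=CCCc1cc(OC)c(O[Si](C)(C)C(C)(C)C)c(CC=C(C)C)c1O[Si](C)(C)C(C)(C)C
F7 | step 9 | rac-1-{3,4-bis[(tert-butyldimethylsilyl)oxy]-2-(3-methylbut-2-en-1-yl)phenyl}-3-{2,4-bis[(tert-butyldimethylsilyl)oxy]-5-methoxy-3-(3-methylbut-2-en-1-yl)phenyl}propan-1-ol | COc1cc(CCC(O)c2ccc(O[Si](C)(C)C(C)(C)C)c(O[Si](C)(C)C(C)(C)C)c2CC=C(C)C)c(O[Si](C)(C)C(C)(C)C)c(CC=C(C)C)c1O[Si](C)(C)C(C)(C)C
F8 | step 6 | 2-allyl-1-bromo-3,4-bis(methoxymethoxy)benzene | COCOc1ccc(Br)c(CC=C)c1OCOC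
F9 | step 3 | 6-methoxy-7-[(2-methylbut-3-en-2-yl)oxy]-2H-chromen-2-one | COc1cc2ccc(=O)oc2cc1OC(C)(C)C=C
F10 | step 3 | 7-hydroxy-6-methoxy-8-(3-methylbut-2-en-1-yl)-2H-chromen-2-one | COc1cc2ccc(=O)oc2c(CC=C(C)C)c1O
F11 | step 3 | 7-[(tert-butyldimethylsilyl)oxy]-6-methoxy-8-(3-methylbut-2-en-1-yl)-2H-chromen-2-one | COc1cc2ccc(=O)oc2c(CC=C(C)C)c1O[Si](C)(C)C(C)(C)C
A1 | alternative 1 | (E)-1-[3,4-bis(methoxymethoxy)-2-(3-methylbut-2-en-1-yl)phenyl]-3-[2-hydroxy-5-methoxy-4-(methoxymethoxy)-3-(3-methylbut-2-en-1-yl)phenyl]prop-2-en-1-one | COCOc1ccc(C(=O)/C=C/c2cc(OC)c(OCOC)c(CC=C(C)C)c2O)c(CC=C(C)C)c1OCOC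
A2 | alternative 1 | (1R)-1-[3,4-bis(methoxymethoxy)-2-(3-methylbut-2-en-1-yl)phenyl]-3-[2-hydroxy-5-methoxy-4-(methoxymethoxy)-3-(3-methylbut-2-en-1-yl)phenyl]propan-1-ol | COCOc1ccc([C@H](O)CCc2cc(OC)c(OCOC)c(CC=C(C)C)c2O)c(CC=C(C)C)c1OCOC
A3 | alternative 2 | 6-(hydroxymethyl)-4-methoxy-2-(3-methylbut-2-en-1-yl)benzene-1,3-diol | COc1cc(CO)c(O)c(CC=C(C)C)c1O
A4 | alternative 2 | 3-(3-methylbut-2-en-1-yl)-4-vinylbenzene-1,2-diol | C=Cc1ccc(O)c(O)c1CC=C(C)C
A5 | alternative 3 | rac-7-[(tert-butyldimethylsilyl)oxy]-2-ethoxy-6-methoxy-8-(3-methylbut-2-en-1-yl)-2H-chromene | CCOC1C=Cc2cc(OC)c(O[Si](C)(C)C(C)(C)C)c(CC=C(C)C)c2O1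
A6 | alternative 3 | {3,4-bis[(tert-butyldimethylsilyl)oxy]-2-(3-methylbut-2-en-1-yl)phenyl}boronic acid | OB(O)c1ccc(O[Si](C)(C)C(C)(C)C)c(O[Si](C)(C)C(C)(C)C)c1CC=C(C)C
A7 | alternative 3 | (2S)-2-{3,4-bis[(tert-butyldimethylsilyl)oxy]-2-(3-methylbut-2-en-1-yl)phenyl}-7-[(tert-butyldimethylsilyl)oxy]-6-methoxy-8-(3-methylbut-2-en-1-yl)-2H-chromene | COc1cc2c(c(CC=C(C)C)c1O[Si](C)(C)C(C)(C)C)O[C@H](c1ccc(O[Si](C)(C)C(C)(C)C)c(O[Si](C)(C)C(C)(C)C)c1CC=C(C)C)C=C2
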